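**Strategy.** The target is a C2-symmetric biaryl whose only stereocentres are two methyl-bearing benzylic CH groups, each on ring carbon C1 of its ring (phenolic oxygen on C6, biaryl bond at C3, methyl on C4). This aryl–CH(CH3)–vinyl pattern arises when a nickel hydride and ethylene add in the branched sense to a styrene-type vinyl group. Both benzylic C–C bonds and both stereocentres are therefore made in one operation by twofold nickel-catalysed asymmetric hydrovinylation of 4,4'-dimethoxy-2,2'-dimethyl-5,5'-divinylbiphenyl with ethylene. The precursor is an achiral divinylbiaryl bis(methyl ether). The terminal alkenes formed then take up the last four chain carbons, and the ethers are cleaved at the end.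

Key step: step 4

Remarks on the chemistry:
- Each ring has only one substituent ortho to the biaryl bond, so the axis rotates freely. The two benzylic centres are the only stereo-elements, both are (S) in the target, and the (R,S) isomer counts as meso.
- Assumption: the (Ra,Sc,Sc) antipode of the BINOL/bis(1-phenylethyl)amine phosphoramidite is taken as the one that delivers the (S)-3-arylbut-1-ene. If a trial on 2-methoxy-4-methylstyrene shows the opposite sense, the mirror-image ligand is used and nothing else changes.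
- Methyl ethers are kept as phenol protection. They pass every step unchanged and can be removed by thiolate without acid, which the phenol/trisubstituted-alkene pair would not tolerate.

**Step 1**
Reactants: 1 4-bromo-3-methylanisole (two molecules)
Product: 2 4,4'-dimethoxy-2,2'-dimethylbiphenyl
Conditions: NiCl2(PPh3)2 (10 mol%), PPh3 (20 mol%), Zn dust (1.5 equiv), Et4NI (1 equiv), THF, 50 °C
Reagents that add atoms: none
Why: Nickel-catalysed reductive homocoupling of an aryl bromide (Ullmann-type), in which zinc keeps the catalyst in the zerovalent state for oxidative addition into C–Br; one ortho methyl per ring is tolerated and the methoxy group is inert.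

**Step 2**
Reactants: 2 4,4'-dimethoxy-2,2'-dimethylbiphenyl
Product: 3 5,5'-dibromo-4,4'-dimethoxy-2,2'-dimethylbiphenyl
Conditions: NBS (2.1 equiv), MeCN, 0 °C to rt, dark
Reagents that add atoms: N-bromosuccinimide, O=C1CCC(=O)N1Br
Why: Electrophilic aromatic bromination, directed in each ring to C5, which is ortho to methoxy and para to methyl and far less hindered than C3 between the two substituents; the polar solvent and exclusion of light disfavour benzylic radical bromination.

**Step 3**
Reactants: 3 5,5'-dibromo-4,4'-dimethoxy-2,2'-dimethylbiphenyl; 4 potassium vinyltrifluoroborate (3 equiv)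
Product: 5 4,4'-dimethoxy-2,2'-dimethyl-5,5'-divinylbiphenyl
Conditions: PdCl2(dppf)·CH2Cl2 (5 mol%), Cs2CO3 (6 equiv), THF/H2O 9:1, 80 °C; product kept cold with a trace of BHT
Reagents that add atoms: potassium vinyltrifluoroborate (4), C=C[B-](F)(F)F.[K+]
Why: Twofold Suzuki–Miyaura vinylation, the trifluoroborate releasing vinylboronic acid slowly under aqueous base so that homocoupling and Heck-type follow-up of the new styrene are limited; the aryl ethers and the biaryl are inert.

**Step 4**
Reactants: 5 4,4'-dimethoxy-2,2'-dimethyl-5,5'-divinylbiphenyl; 6 ethylene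
Product: 7 5,5'-bis[(2S)-but-3-en-2-yl]-4,4'-dimethoxy-2,2'-dimethylbiphenyl
Conditions: [Ni(C3H5)Br]2 (3 mol%), (Ra,Sc,Sc)-O,O'-(1,1'-binaphthalene-2,2'-diyl) N,N-bis(1-phenylethyl)phosphoramidite (6 mol%), Na[B(C6H3-3,5-(CF3)2)4] (7 mol%), ethylene (1 atm), CH2Cl2, −70 °C; quenched cold at full conversion
Reagents that add atoms: ethylene (6), C=C
Why: The cationic nickel hydride formed from the allylnickel bromide dimer, the phosphoramidite and the sodium borate under ethylene adds to each aryl vinyl group to give an η3-benzylnickel species, ethylene inserts into the benzylic Ni–C bond, and β-hydride elimination releases the 3-arylbut-1-ene and returns the hydride. The closest known reaction type is the nickel-catalysed asymmetric hydrovinylation of vinylarenes, alkoxy-substituted ones included, here run at two equivalent and independent sites of one molecule. No ring is closed. Each new benzylic stereocentre is set under catalyst control, the chiral phosphoramidite choosing the enantioface of the vinyl group; because the sites are remote, the (S,S) compound should dominate and wrong-face events should end up almost entirely in the meso isomer. The step needs branched regioselectivity, which the benzylic (η3) stabilisation secures, and chemoselectivity against isomerisation to the conjugated 2-arylbut-2-ene and against oligomerisation, which the low temperature, the monodentate ligand with a weakly coordinating anion and the cold quench should secure; the ortho methoxy groups and the biaryl are spectators.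

**Step 5**
Reactants: 7 5,5'-bis[(2S)-but-3-en-2-yl]-4,4'-dimethoxy-2,2'-dimethylbiphenyl; 8 1-bromo-2-methylprop-1-ene (3 equiv)
Product: 10 4,4'-dimethoxy-2,2'-dimethyl-5,5'-bis[(2S)-6-methylhept-5-en-2-yl]biphenyl, via bis(B-alkyl-9-BBN) borane 9 (not isolated)
Conditions: 9-BBN-H (2.5 equiv), THF, 0 °C to rt; then 8, PdCl2(dppf)·CH2Cl2 (5 mol%), 3 M aq NaOH, THF, 60 °C
Reagents that add atoms: 1-bromo-2-methylprop-1-ene (8), CC(C)=CBr; 9-BBN-H, B1C2CCCC1CCC2 (its boron ring stays only in 9)
Why: Anti-Markovnikov hydroboration of the two monosubstituted alkenes with 9-BBN-H followed by B-alkyl Suzuki–Miyaura coupling of the primary alkylboranes with the alkenyl bromide; the benzylic stereocentres take no part and keep their (S) configuration.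

**Step 6**
Reactants: 10 4,4'-dimethoxy-2,2'-dimethyl-5,5'-bis[(2S)-6-methylhept-5-en-2-yl]biphenyl
Product: 12 2,2'-dimethyl-5,5'-bis[(2S)-6-methylhept-5-en-2-yl]biphenyl-4,4'-diol, via disodium bisphenolate 11 (not isolated)
Conditions: NaSEt (10 equiv), DMF, 140 °C; then cold 1 M HCl to pH 5
Reagents that add atoms: none
Why: SN2 demethylation of both aryl methyl ethers by ethanethiolate in a dipolar aprotic solvent gives the bisphenolate, which is protonated on work-up to the target 12; the acid-free conditions spare the trisubstituted alkenes (no cyclisation of phenol onto alkene) and the non-acidic benzylic stereocentres.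

**Compound list**
1 | 4-bromo-3-methylanisole | COc1ccc(Br)c(C)c1 | starting material
2 | 4,4'-dimethoxy-2,2'-dimethylbiphenyl | COc1ccc(-c2ccc(OC)cc2C)c(C)c1 | intermediate
3 | 5,5'-dibromo-4,4'-dimethoxy-2,2'-dimethylbiphenyl | COc1cc(C)c(-c2cc(Br)c(OC)cc2C)cc1Br | intermediate
4 | potassium vinyltrifluoroborate | C=C[B-](F)(F)F.[K+] | starting material
5 | 4,4'-dimethoxy-2,2'-dimethyl-5,5'-divinylbiphenyl | C=Cc1cc(-c2cc(C=C)c(OC)cc2C)c(C)cc1OC | intermediate
6 | ethylene | C=C | starting material
7 | 5,5'-bis[(2S)-but-3-en-2-yl]-4,4'-dimethoxy-2,2'-dimethylbiphenyl | C=C[C@H](C)c1cc(-c2cc([C@@H](C)C=C)c(OC)cc2C)c(C)cc1OC | intermediate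
8 | 1-bromo-2-methylprop-1-ene | CC(C)=CBr | starting material
9 | 5,5'-bis[(2S)-4-(9-borabicyclo[3.3.1]nonan-9-yl)butan-2-yl]-4,4'-dimethoxy-2,2'-dimethylbiphenyl | B1(CC[C@H](C)c2cc(-c3cc([C@@H](C)CCB4C5CCCC4CCC5)c(OC)cc3C)c(C)cc2OC)C6CCCC1CCC6 | intermediate (not isolated)
10 | 4,4'-dimethoxy-2,2'-dimethyl-5,5'-bis[(2S)-6-methylhept-5-en-2-yl]biphenyl | CC(C)=CCC[C@H](C)c1cc(-c2cc([C@@H](C)CCC=C(C)C)c(OC)cc2C)c(C)cc1OC | intermediate
11 | disodium 2,2'-dimethyl-5,5'-bis[(2S)-6-methylhept-5-en-2-yl]biphenyl-4,4'-diolate | CC(C)=CCC[C@H](C)c1cc(-c2cc([C@@H](C)CCC=C(C)C)c([O-])cc2C)c(C)cc1[O-].[Na+].[Na+] | intermediate (not isolated)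
12 | 2,2'-dimethyl-5,5'-bis[(2S)-6-methylhept-5-en-2-yl]biphenyl-4,4'-diol | CC(C)=CCC[C@H](C)c1cc(-c2cc([C@@H](C)CCC=C(C)C)c(O)cc2C)c(C)cc1O | target

**Step count and risks**
Total steps: 6. Longest linear sequence: 6 steps (from 1).

Steps most likely to fail:

1. Step 4. The risks are incomplete enantioface control at either vinyl group, isomerisation of the new terminal alkene into conjugation with loss of the stereocentre, and oligomerisation of the electron-rich divinylarene on the cationic catalyst. Wrong-face addition feeds the meso diastereomer, which will be hard to remove because the two centres are far apart. The fallback sets out from 3 and returns at 7; it forms the benzylic stereocentres by C–CH3 bond formation instead of C–vinyl bond formation. Twofold Mizoroki–Heck reaction of 3 with methyl acrylate (Pd(OAc)2, P(o-tol)3, NaOAc, DMF, 110 °C) should give 5,5'-bis[(E)-2-(methoxycarbonyl)ethenyl]-4,4'-dimethoxy-2,2'-dimethylbiphenyl F1. Reduction with i-Bu2AlH (CH2Cl2, −78 °C) should give 5,5'-bis[(E)-3-hydroxyprop-1-enyl]-4,4'-dimethoxy-2,2'-dimethylbiphenyl F2. PBr3 (Et2O, 0 °C) should give 5,5'-bis[(E)-3-bromoprop-1-enyl]-4,4'-dimethoxy-2,2'-dimethylbiphenyl F3, used crude. Copper-catalysed enantioselective SN2' methylation (MeMgBr, CuBr·SMe2, the Taniaphos ferrocenyl diphosphine antipode that gives the (S) branched product, CH2Cl2, −75 °C) should then give 7.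

2. Step 5. The risks are incomplete twofold coupling through protodeboronation or β-hydride elimination of the alkylpalladium, and loss of the volatile alkenyl bromide from the warm mixture. The fallback sets out from 7 and returns at 10; it reverses the polarity so that the chain carbon is the electrophile. 7 is hydroborated as in step 5 to 9, which is oxidised (NaOH, H2O2, 0 °C) to 5,5'-bis[(2S)-4-hydroxybutan-2-yl]-4,4'-dimethoxy-2,2'-dimethylbiphenyl F4. Appel-type iodination (I2, PPh3, imidazole, CH2Cl2, 0 °C) should give 5,5'-bis[(2S)-4-iodobutan-2-yl]-4,4'-dimethoxy-2,2'-dimethylbiphenyl F5. Copper-catalysed coupling with (2-methylprop-1-enyl)magnesium bromide (Li2CuCl4 cat., THF, −20 to 0 °C) should give 10.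

3. Step 6. The risks are stalling after the first demethylation, since the phenolate formed makes the second ether a poorer leaving group and the dianion may be poorly soluble, and addition of thiol to the alkenes on long heating or during work-up. The fallback sets out from 3 and returns at 12; it changes the phenol protection to a fluoride-labile silyl ether so that no dealkylation is needed at the end. BBr3 (CH2Cl2, −78 to 0 °C) should cleave both ethers of 3, which has no alkene, to 5,5'-dibromo-2,2'-dimethylbiphenyl-4,4'-diol F6. TIPSCl and imidazole (DMF, rt) should give 5,5'-dibromo-2,2'-dimethyl-4,4'-bis(triisopropylsilyloxy)biphenyl F7. The conditions of steps 3, 4 and 5 (with K3PO4 in place of NaOH in the coupling) should then give in turn: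
   - 2,2'-dimethyl-4,4'-bis(triisopropylsilyloxy)-5,5'-divinylbiphenyl F8;
   - 5,5'-bis[(2S)-but-3-en-2-yl]-2,2'-dimethyl-4,4'-bis(triisopropylsilyloxy)biphenyl F9;
   - the borane 5,5'-bis[(2S)-4-(9-borabicyclo[3.3.1]nonan-9-yl)butan-2-yl]-2,2'-dimethyl-4,4'-bis(triisopropylsilyloxy)biphenyl F10, not isolated;
   - 2,2'-dimethyl-5,5'-bis[(2S)-6-methylhept-5-en-2-yl]-4,4'-bis(triisopropylsilyloxy)biphenyl F11.

   Bu4NF (THF, 0 °C) should then release 12.

**Further compounds**
F1 | step 4 | 5,5'-bis[(E)-2-(methoxycarbonyl)ethenyl]-4,4'-dimethoxy-2,2'-dimethylbiphenyl | COC(=O)/C=C/c1cc(-c2cc(/C=C/C(=O)OC)c(OC)cc2C)c(C)cc1OC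
F2 | step 4 | 5,5'-bis[(E)-3-hydroxyprop-1-enyl]-4,4'-dimethoxy-2,2'-dimethylbiphenyl | OC/C=C/c1cc(-c2cc(/C=C/CO)c(OC)cc2C)c(C)cc1OC
F3 | step 4 | 5,5'-bis[(E)-3-bromoprop-1-enyl]-4,4'-dimethoxy-2,2'-dimethylbiphenyl | BrC/C=C/c1cc(-c2cc(/C=C/CBr)c(OC)cc2C)c(C)cc1OC
F4 | step 5 | 5,5'-bis[(2S)-4-hydroxybutan-2-yl]-4,4'-dimethoxy-2,2'-dimethylbiphenyl | OCC[C@H](C)c1cc(-c2cc([C@@H](C)CCO)c(OC)cc2C)c(C)cc1OC
F5 | step 5 | 5,5'-bis[(2S)-4-iodobutan-2-yl]-4,4'-dimethoxy-2,2'-dimethylbiphenyl | ICC[C@H](C)c1cc(-c2cc([C@@H](C)CCI)c(OC)cc2C)c(C)cc1OC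
F6 | step 6 | 5,5'-dibromo-2,2'-dimethylbiphenyl-4,4'-diol | Oc1cc(C)c(-c2cc(Br)c(O)cc2C)cc1Br
F7 | step 6 | 5,5'-dibromo-2,2'-dimethyl-4,4'-bis(triisopropylsilyloxy)biphenyl | CC(C)[Si](Oc1cc(C)c(-c2cc(Br)c(O[Si](C(C)C)(C(C)C)C(C)C)cc2C)cc1Br)(C(C)C)C(C)C
F8 | step 6 | 2,2'-dimethyl-4,4'-bis(triisopropylsilyloxy)-5,5'-divinylbiphenyl | C=Cc1cc(-c2cc(C=C)c(O[Si](C(C)C)(C(C)C)C(C)C)cc2C)c(C)cc1O[Si](C(C)C)(C(C)C)C(C)C
F9 | step 6 | 5,5'-bis[(2S)-but-3-en-2-yl]-2,2'-dimethyl-4,4'-bis(triisopropylsilyloxy)biphenyl | C=C[C@H](C)c1cc(-c2cc([C@@H](C)C=C)c(O[Si](C(C)C)(C(C)C)C(C)C)cc2C)c(C)cc1O[Si](C(C)C)(C(C)C)C(C)C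
F10 | step 6 | 5,5'-bis[(2S)-4-(9-borabicyclo[3.3.1]nonan-9-yl)butan-2-yl]-2,2'-dimethyl-4,4'-bis(triisopropylsilyloxy)biphenyl | B1(CC[C@H](C)c2cc(-c3cc([C@@H](C)CCB4C5CCCC4CCC5)c(O[Si](C(C)C)(C(C)C)C(C)C)cc3C)c(C)cc2O[Si](C(C)C)(C(C)C)C(C)C)C6CCCC1CCC6
F11 | step 6 | 2,2'-dimethyl-5,5'-bis[(2S)-6-methylhept-5-en-2-yl]-4,4'-bis(triisopropylsilyloxy)biphenyl | CC(C)=CCC[C@H](C)c1cc(-c2cc([C@@H](C)CCC=C(C)C)c(O[Si](C(C)C)(C(C)C)C(C)C)cc2C)c(C)cc1O[Si](C(C)C)(C(C)C)C(C)C
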